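The runs are simulated for substances that don't exist, and the scatter is random.

The flask holds a small charge, 0.019 M of starting material, so from the earlier runs I wanted the correction that dilution makes to a run I already knew.

| flask | starting material | reagent | free catalyst | remark | time |
|---|---|---|---|---|---|
| amber | 0.027 M | 1.1 equiv | 2 mol% | run made earlier |  |
| violet | 0.042 M | 1.1 equiv | 2 mol% | run made earlier |  |
| teal | 0.019 M | 2.2 equiv | 2 mol% | run made earlier |  |
| flask | 0.019 M | 1.10 equiv | 2 mol% |  | 50 h |

| run | time / h | product / % |
|---|---|---|
| amber | 12.0 | 39.7 |
| amber | 15.0 | 48.8 |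
| amber | 20.0 | 58.5 |
| amber | 30.0 | 69.6 |
| amber | 40.0 | 74.4 |
| amber | 48.0 | 76.4 |
| violet | 12.0 | 47.8 |
| violet | 15.0 | 55.7 |
| violet | 20.0 | 67.0 |
| violet | 30.0 | 74.5 |
| violet | 40.0 | 79.5 |
| violet | 48.0 | 77.9 |
| teal | 12.0 | 40.4 |
| teal | 20.0 | 58.3 |
| teal | 25.0 | 64.0 |
| teal | 40.0 | 74.5 |
| teal | 48.0 | 75.7 |

(readings scatter by 1 percentage point)

- time up to 50 h at which product stands highest
- the amount of product, in percent of the starting material charged, at that time

Did more reagent lift the end? Teal, at 0.019 M like the flask, had twice the flask's equivalents and read 75.7% at 48.0 h, against amber's 76.4% at 48.0 h. Amber differed from teal in [starting material] as well, so this was a rough test, but I chose to put no reagent term into the correction.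

Did concentration lift it? Violet held 1.56 times amber's [starting material] and read 77.9% at 48.0 h. That gave me 3.4 percentage points per natural-log unit of [starting material], which I called the dilution slope: the last reading gained per such unit at constant equivalents and catalyst loading. With 1 point of scatter on each reading, it was a rough value.

How far down did that put the flask? Its [starting material] is 0.704 of amber's, so, taking amber's last reading as the starting point, I reckoned 75.2%. Amber's readings still rose, by 2 points from 40.0 h to 48.0 h, so I placed the highest point at 50 h.

The forecast gave 72% at 50 h, lower than my figure, and said: “The product is probably still rising or flat at 50 h.”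

The flask gave 75.1% at 50.0 h.

    starting material + free catalyst → catalyst intermediate A (k = 0.120 M⁻¹ s⁻¹)
    reagent + catalyst intermediate A → catalyst intermediate B (k = 0.117 M⁻¹ s⁻¹)
    catalyst intermediate B → by-product + catalyst intermediate C (k = 0.00126 s⁻¹)
    catalyst intermediate C ⇌ free catalyst + product (K = 0.870 M, k = 0.00294 s⁻¹)
    free catalyst + product → spent catalyst A (k = 0.00272 M⁻¹ s⁻¹)
    2 free catalyst → spent catalyst B (k = 0.0194 M⁻¹ s⁻¹)

The flask ended 0.10 points from my reckoning. The same slope put a neighbour flask with 0.076 M of starting material at 79.9%; that neighbour stood at 79.4%, 7.4 points above the forecast's number. In the flask, free catalyst was used towards catalyst intermediate A 74 times as fast as towards spent catalyst A, an off-cycle form, at 12.2 h, but 14 times as fast at 50.0 h. At that last time spent catalyst A held 75.9% of the catalyst charged, with 23% of the starting material still left.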